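- In a closed, stirred vessel of constant volume we follow fractions of the charge, and the nearest simulated run to this flask is delta, which held twice the starting material and was read at the asked time.

| flask | starting material | remark | time |
|---|---|---|---|
| zeta | 5 mM | run made earlier |  |
| delta | 20 mM | run made earlier |  |
| flask | 10 mM |  | 5.0 min |

- zeta (time / min: target / %, intermediate C / %): 0.500: 0, 0; 1.00: 0.2, 3.8; 2.50: 7.6, 12.8; 6.00: 40.2, 14.5
- delta (time / min: target / %, intermediate C / %): 1.50: 2.6, 6.9; 3.00: 11.8, 14.7; 5.00: 30.3, 16.3; 6.00: 40.8, 15.4

(scatter of a reading: 0.5 percentage points)



1. target present at 5.0 min, in percent of the starting material charged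
2. intermediate C present at 5.0 min, in percent of the starting material charged
3. intermediate B present at 5.0 min, in percent of the starting material charged

- Zeta and delta differ in charge by a factor of 4.00, yet at 6.00 min they differ by 0.6 percentage points in target and 0.9 points in intermediate C, against a scatter of 0.5 points per reading.
- So we read the steps as first-order: each rate follows the concentration of its own substrate, and the fractions don't feel the charge. We therefore put this flask where delta stood at 5.00 min, with target 30.3 % and intermediate C 16.3 %.
- In delta at that time, the charge minus target minus intermediate C leaves 53.4 %. This is the unseen share, and we carry it.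
- In a closed vessel it holds intermediate B and whatever stands ahead of it, so for this flask we take it as a ceiling on intermediate B, read with its scatter, and not as an estimate of intermediate B itself.
- Against the mean of both runs at 6.00 min, the share shrinks at 0.181 min⁻¹, a reading with its scatter.
- The forecast gives target 30.3 % (29 % to 31.6 %), intermediate C 16.1 % (15.1 % to 17.1 %) and intermediate B 15.5 % (10.5 % to 20.5 %). On intermediate B it stands lower than our unseen share, and it says: “This estimate is loose, because a sharper lag would allow a lower value.”
- The flask gives target 30.9 %, intermediate C 16.2 % and intermediate B 52.7 %, the largest pool and the resting state here. At that time intermediate B is made at 0.0301 of the rate at which it is used up, each step taken net. The flask's own unseen share is 52.9 %, beside 53.4 % from delta, and intermediate B is nearly all of it.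

    intermediate B → intermediate C (k = 0.00280 s⁻¹)
    intermediate C → target (k = 0.00990 s⁻¹)
    intermediate A → intermediate B (k = 0.0260 s⁻¹)
    starting material → intermediate A (k = 0.0330 s⁻¹)

- For the same charge read at 20 min, 53.4 % shrinking at 0.181 min⁻¹ gives 3.52 %. The computed intermediate B there is 4.25 %.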